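## Analysis of the target

Target 33 is a eudesman-12,8-olide in which an oxygen atom bridges C1 and C4, so that ring A and this oxygen form a 7-oxabicyclo[2.2.1]heptane with the C15 methyl group on the bridgehead C4. Ring B (C5 to C10) is fused to the C5–C10 bond of that bicycle through the exo bond C5–C6 and the endo bond C10–C9, with the C14 methyl group exo on the quaternary C10. The fusion is therefore trans on a rigid bicycle, and ring B is strained. There are eight stereocentres (1R,4S,5S,6S,7S,8S,9S,10S in eudesmane numbering); around ring B, C6–O (angelate) is trans to C7–C11, C7–C11 is cis to C8–O (cis-fused lactone), and C8–O is trans to C9–OH. The sensitive groups are the α-methylene lactone (Michael acceptor, reducible) and the angelate, which isomerises to the tiglate and is hard to put on a hindered alcohol. Two features make the synthesis hard: a carbanion at C5 or C10 expels the bridging oxygen from C4 or C1, and a C5 centre next to a carbonyl group would epimerise to the unstrained cis-fused ring. The strategy rests on the triad C6–O, C7–C11, C8–O: these three bonds sit trans,cis on adjacent carbons of ring B and can be written as the addition of a carbon radical (C11) and an oxygen radical across a C6=C7 double bond, with C11 tethered to the C8 oxygen.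

## Retrosynthetic reasoning

**33 ⇒ 32 ⇒ 31 ⇒ 30.** The O–Si bond at C9 of 32 is cut last. The exocyclic C11=C13 double bond is traced back through ammonium salt 31 to Mannich base 30. This keeps the Michael acceptor masked while the N–O bond is reduced and while C6–OH is acylated; the forward step only has to N-methylate and eliminate.

**30 ⇒ 28 + 29; 28 ⇒ 27.** The ester C–O bond at C6 is cut to alcohol 28 and angelic acid 29. It is cut late because the angelate would not survive the enolate and radical steps. Alcohol 28 comes from alkoxyamine 27 by N–O reduction, so the nitroxide fragment of the key step also protects C6–O through the lactone chemistry.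

**27 ⇒ 26 ⇒ 25 ⇒ 24.** The C11–C13 bond is cut (aminomethylation of the enolate of lactone 26), and the C12 carbonyl is traced to the acetal carbon of 24 through lactol 25. Only oxidation level changes; the skeleton is already complete in 24.

**24 ⇒ 22 + 23 (key disconnection).** The C7–C11 and C6–O bonds are cut. Both lie on the C6=C7 alkene of 22, whose C8 oxygen carries the bromoacetal that holds C11 and C12. The forward step must form C7–C11 on the face of C8–O and then attach nitroxide 23 to C6 on the opposite face. One operation gives the acetal ring, two stereocentres and all carbons of the lactone except C13.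

**22 ⇒ 20 + 21.** The acetal C–O bond at C8 is cut to allylic alcohol 20 and ethyl vinyl ether 21. This is the only place where the two-carbon tether can be attached without touching a stereocentre.

**20 ⇒ 19 ⇒ 18.** After exchange of the C8 protecting group, the C6=C7 bond of 19 is cut to the two vinyl groups of 18. Cutting here, and not next to a carbonyl group, keeps C5 non-enolisable at every stage. The forward ring closure must work against the strain of the trans fusion.

**18 ⇒ 17 ⇒ 15 + 16.** The C8–C9 bond is cut to aldehyde 15 and allyl methoxymethyl ether 16. A reagent-controlled γ-alkoxyallylboration sets C8 and C9 together in the required syn relationship. It also delivers the two oxygens already differentiated (free C9–OH, C8 ether) and brings in C7.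

**15 ⇒ 14 ⇒ 12 + 13.** Absolute configuration is traced to a resolution of racemic aldehyde 12 through the aminals with C2-symmetric diamine 13. The quaternary aldehyde cannot racemise, and the stereocentre that differs sits directly on the aminal carbon.

**12 ⇒ 11 ⇒ 10 ⇒ 9 ⇒ 8.** The C10–C14 bond is cut by way of cyclopropanol 11, silyloxycyclopropane 10 and silyl enol ether 9 of aldehyde 8. Direct enolate methylation is not used, because negative charge on C10 would open the bicycle at C1–O. The cyclopropane route puts the charge on C14, and methylene transfer from the exo face sets C10.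

**8 ⇒ 7 ⇒ 6 ⇒ 5 ⇒ 4.** These are functional-group steps on a fixed skeleton. The C9 aldehyde is masked as the acetal of 7, the C5 vinyl group comes from the aldehyde of 6, and 6 is the C5 epimer of the all-endo hydrogenation product 5 of diene 4. C5 is the only acidic centre of 5, so its equilibration gives the exo C6/endo C9 pattern without ambiguity.

**4 ⇒ 2 + 3; 2 ⇒ 1.** The C1–C10 and C4–C5 bonds are cut, giving 2-methylfuran 3 and ynal 2 (from alkyne 1 by formylation). One cycloaddition gives the oxabicycle with both bridgeheads, and C6 and C9 arrive at different oxidation levels.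

## Alternatives that were turned down

**Alternative 1:** Ring B is cut at C5–C6 and C9–C10, giving diene A1 (C6 to C9 with both oxygens) and dienophile A2 (C5=C10 with C4 as ester, C1 as formyl and C14 in place). The forward key step is a catalysed enantioselective Diels–Alder reaction to cyclohexene A3.
- For: four adjacent stereocentres, including the quaternary C10, come from one catalytic step, and the absolute configuration comes from a catalyst. On these points it is stronger than the chosen route, which needs eight steps and a resolution to reach 15.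
- Against: the C7=C8 alkene of A3 still needs C7–C11 and C8–O with defined configuration, so the triad problem is only moved. The two acetates must be told apart, and the C6 acetate is β to the ester-bearing C5 and prone to elimination.
- Against: the oxygen-bridged ring A must be built last from the formyl and ester carbons, with new stereocentres at C1 and C4 and a late closure of the strained bicycle.
- In its place the chosen route has the bicycle from the first cycloaddition and installs the triad and the lactone carbons in one step (22 → 24).

**Alternative 2:** The C4–O and C1–C10 bonds are cut. In the forward step a Lewis acid opens the C4–C10 bond of a cyclopropane in the precursor of A4, and a tethered aldehyde adds with its oxygen to C4 and its carbon to C10, giving A4.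
- For: both rings of the bicycle and the quaternary C10 with the correct exo/endo pattern at C5 and C10 form in one step. This is more direct than the hydrogenation, epimerisation and cyclopropanation sequence used here (4 → 12).
- Against: C14 arrives as a lactone carbonyl and must be reduced to a methyl group next to the C9 ester, which costs several redox steps. The donor carbon C4 carries only alkyl groups, so the ring opening needs strong activation and a stereodefined cyclopropane.
- Against: none of C7, C8 or the four heteroatom-bearing centres of ring B is addressed, so a step such as 22 → 24 would still be needed.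
- In its place the chosen route carries C6 and C9 at aldehyde level from the start and reaches the radical precursor without redox corrections at C14.

**Alternative 3:** The C5–C10 and C4–O bonds are cut. In the forward step a Lewis acid opens a 1,10-epoxide in the ten-membered-ring precursor of A5 at C10, the C4=C5 alkene attacks C10, and the C1 oxygen captures the C4 cation, giving A5, the triethylsilyl ether of 33.
- For: ring A, ring B and the ether bridge form in one step at the very end with every substituent in place. In step count after the macrocycle it is the strongest of the four.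
- Against: the fully functionalised ten-membered lactone (E-alkene, epoxide face, angelate and methylene lactone present) is harder to make with stereocontrol than 33 itself.
- Against: the C4 cation more readily loses a proton than closes the strained trans-fused oxabicycle, which needs ring A in a boat. The acid-sensitive esters are exposed during the step.
- In its place the chosen route sets each stereocentre in a step with a defined control element and never has to form the ether bridge on a finished ring B.

Key step: step 16

Remark: eudesmane numbering is used throughout; 4–12 are racemates drawn as the enantiomer carried on after step 9, and centres formed as mixtures (enol ether geometry of 9, C9 of 10 and 11, acetal carbon of 22 and 24, C12 of 25, C11 of 27–31) are drawn as one isomer or left open.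

## Steps

Step 1
Reactants: 1 3,3-diethoxyprop-1-yne
Product: 2 4,4-diethoxybut-2-ynal
Conditions: n-BuLi, THF, −78 °C; DMF, −78 → 0 °C; inverse quench into KH2PO4 (aq)
Reagents that add atoms: N,N-dimethylformamide, CN(C)C=O
Why: Formylation of a lithium acetylide with a formamide; the buffered inverse quench frees the ynal without conjugate addition of the liberated amine.

Step 2
Reactants: 2 4,4-diethoxybut-2-ynal; 3 2-methylfuran
Product: 4 rac-3-(diethoxymethyl)-1-methyl-7-oxabicyclo[2.2.1]hepta-2,5-diene-2-carbaldehyde
Conditions: 3 (neat, excess), BHT (trace), 45 °C, sealed vessel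
Reagents that add atoms: none
Why: Thermal Diels–Alder reaction of a furan with an acetylenic aldehyde; the unsubstituted, more nucleophilic α-carbon of 3 bonds to the β-carbon of the ynal, so the formyl-bearing carbon (C5) should end next to the methyl bridgehead (C4) and the acetal-bearing carbon (C10) next to C1. Only the two bridgeheads are stereogenic, and the adduct is racemic.

Step 3
Reactants: 4 rac-3-(diethoxymethyl)-1-methyl-7-oxabicyclo[2.2.1]hepta-2,5-diene-2-carbaldehyde
Product: 5 rac-3-endo-(diethoxymethyl)-1-methyl-7-oxabicyclo[2.2.1]heptane-2-endo-carbaldehyde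
Conditions: H2 (3 atm), 10% Pd/C, EtOAc, rt
Reagents that add atoms: none
Why: Heterogeneous hydrogenation of both strained double bonds from the exo face (the face of the oxygen bridge), which should leave the formyl and acetal groups endo and cis.

Step 4
Reactants: 5 rac-3-endo-(diethoxymethyl)-1-methyl-7-oxabicyclo[2.2.1]heptane-2-endo-carbaldehyde
Product: 6 rac-3-endo-(diethoxymethyl)-1-methyl-7-oxabicyclo[2.2.1]heptane-2-exo-carbaldehyde
Conditions: K2CO3, MeOH, rt
Reagents that add atoms: none
Why: Base-mediated epimerisation α to an aldehyde; C5 is the only acidic centre, and relief of the eclipsing between the two endo groups should drive it to the exo aldehyde. The protic medium reprotonates the enolate before it can expel the C4–O bridge.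

Step 5
Reactants: 6 rac-3-endo-(diethoxymethyl)-1-methyl-7-oxabicyclo[2.2.1]heptane-2-exo-carbaldehyde
Product: 7 rac-3-endo-(diethoxymethyl)-2-exo-ethenyl-1-methyl-7-oxabicyclo[2.2.1]heptane
Conditions: Ph3PCH3Br, KOt-Bu, THF, 0 °C
Reagents that add atoms: methyltriphenylphosphonium bromide, C[P+](c1ccccc1)(c1ccccc1)c1ccccc1.[Br-]
Why: Wittig methylenation; the aldehyde is already in its thermodynamic configuration, so the basic ylide cannot erode C5, and after this step C5 is no longer enolisable.

Step 6
Reactants: 7 rac-3-endo-(diethoxymethyl)-2-exo-ethenyl-1-methyl-7-oxabicyclo[2.2.1]heptane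
Product: 8 rac-2-exo-ethenyl-1-methyl-7-oxabicyclo[2.2.1]heptane-3-endo-carbaldehyde
Conditions: 1 M HCl, THF, rt
Reagents that add atoms: water, O
Why: Acid hydrolysis of a diethyl acetal; any epimerisation at C10 is immaterial because C10 becomes trigonal in step 7.

Step 7
Reactants: 8 rac-2-exo-ethenyl-1-methyl-7-oxabicyclo[2.2.1]heptane-3-endo-carbaldehyde
Product: 9 rac-2-exo-ethenyl-1-methyl-3-[(trimethylsilyloxy)methylidene]-7-oxabicyclo[2.2.1]heptane
Conditions: Me3SiOTf, Et3N, CH2Cl2, 0 °C
Reagents that add atoms: trimethylsilyl trifluoromethanesulfonate, C[Si](C)(C)OS(=O)(=O)C(F)(F)F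
Why: Soft enolisation of an aldehyde to its silyl enol ether; no free enolate is formed at C10, which would open the bicycle at C1–O by E1cB elimination.

Step 8
Reactants: 9 rac-2-exo-ethenyl-1-methyl-3-[(trimethylsilyloxy)methylidene]-7-oxabicyclo[2.2.1]heptane
Product: 12 rac-2-exo-ethenyl-1,3-exo-dimethyl-7-oxabicyclo[2.2.1]heptane-3-endo-carbaldehyde, via silyloxycyclopropane 10 (not isolated), via cyclopropanol 11 (not isolated)
Conditions: Et2Zn, CH2I2, CH2Cl2, 0 °C; then K2CO3, MeOH, rt
Reagents that add atoms: diiodomethane, ICI
Why: Simmons–Smith cyclopropanation (Furukawa variant) of the electron-rich enol ether, which should react well before the vinyl group; the zinc carbenoid should be delivered to the exo face, guided by the ether bridge, placing the new CH2 exo on C10. Base-induced opening of the cyclopropanol breaks the C9–CH2 bond and gives the α-methyl aldehyde without negative charge on C10.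

Step 9
Reactants: 12 rac-2-exo-ethenyl-1,3-exo-dimethyl-7-oxabicyclo[2.2.1]heptane-3-endo-carbaldehyde; 13 (1R,2R)-N,N′-dimethyl-1,2-diphenylethane-1,2-diamine
Product: 14 (4R,5R)-1,3-dimethyl-4,5-diphenylimidazolidine aminal of aldehyde 15
Conditions: 13 (1 equiv), 4 Å molecular sieves, toluene, 60 °C; chromatography on silica separates 14 from its diastereomer
Reagents that add atoms: none
Why: Aminal formation between an aldehyde and a C2-symmetric secondary 1,2-diamine, used as a covalent resolution; the aminal carbon is not stereogenic, and the two diastereomers differ at the quaternary carbon bonded to it, so they should separate.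

Step 10
Reactants: 14 (4R,5R)-1,3-dimethyl-4,5-diphenylimidazolidine aminal of aldehyde 15
Product: 15 2-exo-ethenyl-1,3-exo-dimethyl-7-oxabicyclo[2.2.1]heptane-3-endo-carbaldehyde as the single enantiomer with 1R,4S bridgeheads (eudesmane numbering)
Conditions: 0.5 M HCl, Et2O/H2O, 0 °C; NaOH (aq) to recover 13
Reagents that add atoms: water, O
Why: Mild acid hydrolysis of the aminal; the α-quaternary aldehyde cannot racemise.

Step 11
Reactants: 15 single-enantiomer aldehyde; 16 allyl methoxymethyl ether
Product: 17 (8S,9S)-homoallylic alcohol with C9–OH and C8–OCH2OCH3 on the C10 side chain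
Conditions: 16, s-BuLi, THF, −78 °C; (+)-Ipc2BOMe (from (−)-α-pinene); BF3·OEt2; then 15, −78 °C; NaOH, H2O2, 0 °C → rt
Reagents that add atoms: none
Why: Brown γ-alkoxyallylboration through a chair transition state; the (Z)-γ-alkoxyallyl unit gives the syn relationship of C8–O and C9–O, and the isopinocampheyl groups from (−)-α-pinene should direct attack to the re face of the aldehyde (9S). Any residual antipode of 15 would be turned into a separable diastereomer.

Step 12
Reactants: 17 (8S,9S)-homoallylic alcohol
Product: 18 9-O-tert-butyldimethylsilyl ether of 17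
Conditions: t-BuMe2SiOTf, 2,6-lutidine, CH2Cl2, 0 °C
Reagents that add atoms: tert-butyldimethylsilyl trifluoromethanesulfonate, CC(C)(C)[Si](C)(C)OS(=O)(=O)C(F)(F)F
Why: Silylation of a hindered secondary alcohol next to a quaternary carbon, which needs the silyl triflate; the methoxymethyl ether should be stable at this temperature.

Step 13
Reactants: 18 9-O-tert-butyldimethylsilyl ether of 17
Product: 19 tricyclic C6=C7 alkene with C8–OCH2OCH3 and C9–OSi(t-Bu)Me2
Conditions: second-generation Grubbs catalyst RuCl2(=CHPh)(H2IMes)(PCy3) (10 mol %), toluene (1 mM), 80 °C, argon purge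
Reagents that add atoms: none
Why: Ring-closing metathesis of two monosubstituted alkenes to a cyclohexene; the conditions are neutral and C5 carries no acidifying group, so the trans fusion cannot leak to cis. High dilution and removal of ethene are meant to offset the strain of the ring.

Step 14
Reactants: 19 tricyclic C6=C7 alkene
Product: 20 tricyclic allylic alcohol with free C8–OH and C9–OSi(t-Bu)Me2
Conditions: Me2BBr, CH2Cl2, −78 °C; then NaHCO3 (aq)
Reagents that add atoms: none
Why: Lewis-acid cleavage of a methoxymethyl ether by a bromoborane at low temperature; the reagent attacks the acetal oxygen and should leave the silyl ether and the bicyclic ether intact.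

Step 15
Reactants: 20 tricyclic allylic alcohol; 21 ethyl vinyl ether
Product: 22 8-O-(2-bromo-1-ethoxyethyl) acetal of 20 (both acetal epimers)
Conditions: NBS, 21 (excess), CH2Cl2, −40 → 0 °C
Reagents that add atoms: N-bromosuccinimide, O=C1CCC(=O)N1Br
Why: Ueno–Stork bromoacetalisation; the bromonium/oxocarbenium ion from the enol ether is captured by the C8 alcohol, and the electron-rich enol ether should react well before the ring alkene.

Step 16
Reactants: 22 8-O-(2-bromo-1-ethoxyethyl) acetal; 23 TEMPO
Product: 24 cis-fused cyclic ethyl acetal with the C6 O-(2,2,6,6-tetramethylpiperidin-1-yl) group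
Conditions: Bu3SnH (1.3 equiv) and 23 (2.6 equiv), each added by syringe pump, toluene (5 mM in 22), 80 °C
Reagents that add atoms: none
Why: Nitroxide 23 abstracts hydrogen from Bu3SnH to give the stannyl radical, which removes bromine from 22; the primary C11 radical adds to C7, and the resulting secondary C6 radical couples with a second molecule of 23. The closest known reaction type is the Ueno–Stork haloacetal radical cyclisation ended by nitroxide capture (tin hydride/nitroxide oxygenative cyclisation). The 2-ethoxytetrahydrofuran ring closes 5-exo-trig. At C7 the tether is anchored on the C8 oxygen, so C11 can reach C7 only on the face of the C8–O bond, which gives the cis ring fusion. At C6 the planar radical has the new C7–C11 bond and the C5–C4 bond on one face, so the bulky nitroxide should couple on the other face and give C6–O trans to C7–C11. The step needs ring closure before capture and capture before hydrogen transfer; slow feeding keeps 23 dilute enough for the fast cyclisation to come first, while radical–nitroxide coupling, which is close to diffusion control, should still outrun hydrogen transfer from the dilute stannane. Both acetal epimers converge, because that carbon later becomes the C12 carbonyl.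

Step 17
Reactants: 24 cyclic ethyl acetal
Product: 25 lactol (C12 hemiacetal, both anomers)
Conditions: 1 M HCl, THF, 0 °C → rt
Reagents that add atoms: water, O
Why: Hydrolysis of a 2-alkoxytetrahydrofuran acetal, which is much faster than cleavage of the hindered secondary silyl ether; the alkoxyamine is inert to dilute acid.

Step 18
Reactants: 25 lactol
Product: 26 cis-fused γ-lactone with the C6 alkoxyamine and C9 silyl ether
Conditions: (n-Pr4N)RuO4 (5 mol %), N-methylmorpholine N-oxide, 4 Å molecular sieves, CH2Cl2, rt
Reagents that add atoms: none
Why: Ley–Griffith oxidation of a lactol to the lactone; the hindered alkoxyamine nitrogen and the silyl ether should not be affected.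

Step 19
Reactants: 26 γ-lactone
Product: 27 11-(dimethylaminomethyl) lactone (Mannich base)
Conditions: LiN(i-Pr)2, THF, −78 °C; CH2=NMe2+ I−, −78 °C → rt
Reagents that add atoms: N,N-dimethylmethyleneiminium iodide, C=[N+](C)C.[I-]
Why: Mannich aminomethylation of a lactone lithium enolate with Eschenmoser salt; C11 is the only enolisable position and C7 carries no leaving group. The configuration at C11 does not matter.

Step 20
Reactants: 27 Mannich base
Product: 28 C6 alcohol (Mannich base retained)
Conditions: Zn dust, AcOH/THF/H2O (3:1:1), 50 °C
Reagents that add atoms: none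
Why: Reductive cleavage of the alkoxyamine N–O bond by zinc in acetic acid; the conjugated methylene lactone does not exist yet, so it cannot be reduced.

Step 21
Reactants: 28 C6 alcohol; 29 angelic acid
Product: 30 C6 angelate (Mannich base retained)
Conditions: 29, 2,4,6-trichlorobenzoyl chloride, Et3N, toluene, rt; then 28, toluene, 75 °C
Reagents that add atoms: none
Why: Yamaguchi-type esterification through the mixed anhydride; no nucleophilic catalyst is used, which limits conjugate addition–elimination and so should keep the (Z) geometry.

Step 22
Reactants: 30 C6 angelate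
Product: 32 9-O-tert-butyldimethylsilyl ether of 33, via trimethylammonium iodide 31 (not isolated)
Conditions: MeI, THF, rt; then NaHCO3 (aq), EtOAc, rt
Reagents that add atoms: none
Why: N-Methylation of the Mannich base followed by E1cB (Hofmann-type) loss of the amine gives the exocyclic C11=C13 bond under conditions too mild to isomerise the angelate.

Step 23
Reactants: 32 9-O-tert-butyldimethylsilyl ether of 33
Product: 33 target, (1R,4S,5S,6S,7S,8S,9S,10S)-6-angeloyloxy-1,4-epoxy-9-hydroxyeudesm-11(13)-en-12,8-olide
Conditions: HF·pyridine, THF, 0 °C → rt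
Reagents that add atoms: none
Why: Fluoride-mediated desilylation under weakly acidic conditions, which should avoid conjugate addition to the methylene lactone and acyl migration or isomerisation of the angelate.

## Compound list

1 | 3,3-diethoxyprop-1-yne | C#CC(OCC)OCC | starting material
2 | 4,4-diethoxybut-2-ynal | O=CC#CC(OCC)OCC | intermediate
3 | 2-methylfuran | Cc1ccco1 | starting material
4 | rac-3-(diethoxymethyl)-1-methyl-7-oxabicyclo[2.2.1]hepta-2,5-diene-2-carbaldehyde (CHO carbon is C6 on C5, acetal carbon is C9 on C10) | O=CC2=C(C(OCC)OCC)[C@H]1C=C[C@]2(C)O1 | intermediate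
5 | rac-3-endo-(diethoxymethyl)-1-methyl-7-oxabicyclo[2.2.1]heptane-2-endo-carbaldehyde | O=C[C@H]2[C@@H](C(OCC)OCC)[C@H]1CC[C@]2(C)O1 | intermediate
6 | rac-3-endo-(diethoxymethyl)-1-methyl-7-oxabicyclo[2.2.1]heptane-2-exo-carbaldehyde | O=C[C@@H]2[C@@H](C(OCC)OCC)[C@H]1CC[C@]2(C)O1 | intermediate
7 | rac-3-endo-(diethoxymethyl)-2-exo-ethenyl-1-methyl-7-oxabicyclo[2.2.1]heptane | C=C[C@@H]2[C@@H](C(OCC)OCC)[C@H]1CC[C@]2(C)O1 | intermediate
8 | rac-2-exo-ethenyl-1-methyl-7-oxabicyclo[2.2.1]heptane-3-endo-carbaldehyde | C=C[C@@H]2[C@@H](C=O)[C@H]1CC[C@]2(C)O1 | intermediate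
9 | rac-2-exo-ethenyl-1-methyl-3-[(trimethylsilyloxy)methylidene]-7-oxabicyclo[2.2.1]heptane (E/Z mixture) | C=C[C@@H]2C(=CO[Si](C)(C)C)[C@H]1CC[C@]2(C)O1 | intermediate
10 | rac-spirocyclopropane at C10 with exo CH2 and a trimethylsilyloxy group on the former C9 | C=C[C@@H]2[C@@]3(C(O[Si](C)(C)C)C3)[C@H]1CC[C@]2(C)O1 | intermediate (not isolated)
11 | rac-spirocyclopropanol corresponding to 10 | C=C[C@@H]2[C@@]3(C(O)C3)[C@H]1CC[C@]2(C)O1 | intermediate (not isolated)
12 | rac-2-exo-ethenyl-1,3-exo-dimethyl-7-oxabicyclo[2.2.1]heptane-3-endo-carbaldehyde | C=C[C@@H]2[C@@](C)(C=O)[C@H]1CC[C@]2(C)O1 | intermediate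
13 | (1R,2R)-N,N′-dimethyl-1,2-diphenylethane-1,2-diamine | CN[C@H](c1ccccc1)[C@@H](c1ccccc1)NC | starting material
14 | (4R,5R)-1,3-dimethyl-4,5-diphenylimidazolidin-2-yl aminal of 15 | C=C[C@@H]2[C@@](C)(C3N(C)[C@H](c4ccccc4)[C@@H](c4ccccc4)N3C)[C@H]1CC[C@]2(C)O1 | intermediate
15 | single enantiomer of 12: bridgeheads 1R,4S (eudesmane numbering), C5 vinyl exo, C10 methyl exo, C10 formyl endo | C=C[C@@H]2[C@@](C)(C=O)[C@H]1CC[C@]2(C)O1 | intermediate
16 | allyl methoxymethyl ether, 3-(methoxymethoxy)prop-1-ene | C=CCOCOC | starting material
17 | (8S,9S)-homoallylic alcohol: C10–CH(OH)–CH(OCH2OCH3)–CH=CH2 side chain, C5 vinyl | C=C[C@@H]2[C@@](C)([C@@H]([C@@H](OCOC)C=C)O)[C@H]1CC[C@]2(C)O1 | intermediate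
18 | 9-O-tert-butyldimethylsilyl ether of 17 | C=C[C@@H]2[C@@](C)([C@@H]([C@@H](OCOC)C=C)O[Si](C)(C)C(C)(C)C)[C@H]1CC[C@]2(C)O1 | intermediate
19 | tricyclic C6=C7 alkene, 8-O-methoxymethyl, 9-O-tert-butyldimethylsilyl | COCO[C@H]1C=C[C@@H]2[C@@](C)([C@@H]1O[Si](C)(C)C(C)(C)C)[C@H]1CC[C@]2(C)O1 | intermediate
20 | tricyclic allylic alcohol, free C8–OH, 9-O-tert-butyldimethylsilyl | O[C@H]1C=C[C@@H]2[C@@](C)([C@@H]1O[Si](C)(C)C(C)(C)C)[C@H]1CC[C@]2(C)O1 | intermediate
21 | ethyl vinyl ether | C=COCC | starting material
22 | 8-O-(2-bromo-1-ethoxyethyl) acetal of 20 (one acetal epimer drawn) | CCO[C@@H](CBr)O[C@H]1C=C[C@@H]2[C@@](C)([C@@H]1O[Si](C)(C)C(C)(C)C)[C@H]1CC[C@]2(C)O1 | intermediate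
23 | TEMPO, (2,2,6,6-tetramethylpiperidin-1-yl)oxyl | CC1(C)CCCC(C)(C)N1[O] | starting material
24 | cis-fused cyclic ethyl acetal with C6 O-(2,2,6,6-tetramethylpiperidin-1-yl) (one acetal epimer drawn) | CCO[C@H]1C[C@H]2[C@H](ON3C(C)(C)CCCC3(C)C)[C@@H]3[C@@](C)([C@H](O[Si](C)(C)C(C)(C)C)[C@H]2O1)[C@H]2CC[C@]3(C)O2 | intermediate
25 | lactol of 24 (C12–OH, both anomers) | OC1C[C@H]2[C@H](ON3C(C)(C)CCCC3(C)C)[C@@H]3[C@@](C)([C@H](O[Si](C)(C)C(C)(C)C)[C@H]2O1)[C@H]2CC[C@]3(C)O2 | intermediate
26 | 12,8-lactone with C6 alkoxyamine and C9 silyl ether | O=C1C[C@H]2[C@H](ON3C(C)(C)CCCC3(C)C)[C@@H]3[C@@](C)([C@H](O[Si](C)(C)C(C)(C)C)[C@H]2O1)[C@H]2CC[C@]3(C)O2 | intermediate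
27 | 11-(dimethylaminomethyl) derivative of 26 | O=C1C(CN(C)C)[C@H]2[C@H](ON3C(C)(C)CCCC3(C)C)[C@@H]3[C@@](C)([C@H](O[Si](C)(C)C(C)(C)C)[C@H]2O1)[C@H]2CC[C@]3(C)O2 | intermediate
28 | C6 alcohol from 27 | O=C1C(CN(C)C)[C@H]2[C@H](O)[C@@H]3[C@@](C)([C@H](O[Si](C)(C)C(C)(C)C)[C@H]2O1)[C@H]2CC[C@]3(C)O2 | intermediate
29 | angelic acid, (Z)-2-methylbut-2-enoic acid | C/C=C(/C)C(=O)O | starting material
30 | C6 angelate of 28 | O=C1C(CN(C)C)[C@H]2[C@H](OC(=O)/C(C)=C\C)[C@@H]3[C@@](C)([C@H](O[Si](C)(C)C(C)(C)C)[C@H]2O1)[C@H]2CC[C@]3(C)O2 | intermediate
31 | trimethylammonium iodide of 30 | O=C1C(C[N+](C)(C)C)[C@H]2[C@H](OC(=O)/C(C)=C\C)[C@@H]3[C@@](C)([C@H](O[Si](C)(C)C(C)(C)C)[C@H]2O1)[C@H]2CC[C@]3(C)O2.[I-] | intermediate (not isolated)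
32 | 9-O-tert-butyldimethylsilyl ether of 33 | C=C1C(=O)O[C@H]2[C@@H]1[C@H](OC(=O)/C(C)=C\C)[C@@H]1[C@@](C)([C@@H]2O[Si](C)(C)C(C)(C)C)[C@H]2CC[C@]1(C)O2 | intermediate
33 | (1R,4S,5S,6S,7S,8S,9S,10S)-6-angeloyloxy-1,4-epoxy-9-hydroxyeudesm-11(13)-en-12,8-olide | C=C1C(=O)O[C@H]2[C@@H]1[C@H](OC(=O)/C(C)=C\C)[C@@H]1[C@@](C)([C@@H]2O)[C@H]2CC[C@]1(C)O2 | target

## Step count and least certain steps

Total step count: 23. Longest linear sequence: 23 steps (1 → 33); the other starting materials enter this one sequence directly.

**Step 16 (key step).** The most likely failure is coupling of 23 with the primary C11 radical before it has cyclised. The second is hydrogen transfer from the stannane to the cyclised C6 radical. Both compete because radical–nitroxide coupling is faster than any ring closure once 23 accumulates. The fallback sets out from 22 and comes back at 24. The bromide of 22 is displaced with KSC(S)OEt (acetone, 50 °C) to give the xanthate F1. Dilauroyl peroxide in refluxing 1,2-dichloroethane then brings about a degenerate xanthate-transfer cyclisation, in which an uncyclised radical can only return to F1, and gives the cyclised C6 xanthate F2. F2, with Bu3SnH and an excess of 23 present from the start, regenerates the C6 radical, which no longer has to cyclise, and gives 24.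

**Step 13.** Metathesis is reversible and the ring being closed is strained by the trans fusion, so the diene may go to oligomers, or the catalyst may decompose before the cyclohexene accumulates. The fallback sets out from 18 and comes back at 19. Ozonolysis of both vinyl groups (O3, CH2Cl2, −78 °C; PPh3) gives the dialdehyde F3. Samarium diiodide (THF, −78 °C) joins C6 and C7 irreversibly and should give the cis-diol F4. Thiocarbonyldiimidazole gives the cyclic thionocarbonate F5, and 1,3-dimethyl-2-phenyl-1,3,2-diazaphospholidine (40 °C) effects the Corey–Winter syn-elimination to 19.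

**Step 8.** Methylene transfer to the C10=C9 enol ether may show poor facial selectivity, because the exo face is also the face of the C5 vinyl group. The vinyl group itself may be cyclopropanated. The fallback sets out from 4 and comes back at 12. Hydrogenation limited to the C2=C3 double bond (H2, one equivalent, 5% Pd/C, EtOAc, 0 °C) gives the enal F6. Me2CuLi with Me3SiCl (THF, −78 °C) adds the methyl group to C10 of the still planar C5=C10 enal from the open exo face, and K2CO3 in MeOH then equilibrates C5, giving the aldehyde F7. Wittig methylenation gives the alkene F8, and acetal hydrolysis (1 M HCl, THF) gives 12. This path is shorter but is not the first choice, because it passes through an enolate at C5 next to the bridging oxygen and needs a conjugate addition to a tetrasubstituted enal.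

**Step 21.** The activated angelic acid may isomerise to the tiglate, and acylation of the hindered C6 hydroxyl may be slow. The fallback sets out from 28 and comes back at 30. Acylation with 2-[bis(2,2,2-trifluoroethoxy)phosphoryl]propanoic acid (DCC, DMAP, CH2Cl2) gives the phosphonopropionate F9. Still–Gennari olefination with acetaldehyde (KN(SiMe3)2, 18-crown-6, THF, −78 °C) then builds the (Z)-2-methylbut-2-enoate on the molecule and gives 30.

## Further compounds

F1 | step 16 | O-ethyl S-alkyl xanthate replacing the bromide of 22 (both acetal epimers) | CCOC(CSC(=S)OCC)O[C@H]1C=C[C@@H]2[C@@](C)([C@@H]1O[Si](C)(C)C(C)(C)C)[C@H]1CC[C@]2(C)O1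
F2 | step 16 | cyclised cis-fused ethyl acetal with the O-ethyl xanthate on C6 (C6 and acetal carbon as mixtures) | CCOC1C[C@H]2C(SC(=S)OCC)[C@@H]3[C@@](C)([C@H](O[Si](C)(C)C(C)(C)C)[C@H]2O1)[C@H]2CC[C@]3(C)O2
F3 | step 13 | dialdehyde from 18 (C6 aldehyde on C5, C7 aldehyde next to C8–OCH2OCH3) | O=C[C@@H]2[C@@](C)([C@@H]([C@@H](OCOC)C=O)O[Si](C)(C)C(C)(C)C)[C@H]1CC[C@]2(C)O1
F4 | step 13 | tricyclic 6,7-cis-diol with 8-O-methoxymethyl and 9-O-tert-butyldimethylsilyl | COCO[C@H]1C(O)C(O)[C@@H]2[C@@](C)([C@@H]1O[Si](C)(C)C(C)(C)C)[C@H]1CC[C@]2(C)O1
F5 | step 13 | cyclic 6,7-thionocarbonate of F4 | COCO[C@H]1C2OC(=S)OC2[C@@H]3[C@@](C)([C@@H]1O[Si](C)(C)C(C)(C)C)[C@H]1CC[C@]3(C)O1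
F6 | step 8 | rac-3-(diethoxymethyl)-1-methyl-7-oxabicyclo[2.2.1]hept-2-ene-2-carbaldehyde | O=CC2=C(C(OCC)OCC)[C@H]1CC[C@]2(C)O1
F7 | step 8 | rac-3-endo-(diethoxymethyl)-1,3-exo-dimethyl-7-oxabicyclo[2.2.1]heptane-2-exo-carbaldehyde | O=C[C@@H]2[C@@](C)(C(OCC)OCC)[C@H]1CC[C@]2(C)O1
F8 | step 8 | rac-3-endo-(diethoxymethyl)-2-exo-ethenyl-1,3-exo-dimethyl-7-oxabicyclo[2.2.1]heptane | C=C[C@@H]2[C@@](C)(C(OCC)OCC)[C@H]1CC[C@]2(C)O1
F9 | step 21 | C6 2-[bis(2,2,2-trifluoroethoxy)phosphoryl]propanoate of 28 | O=C1C(CN(C)C)[C@H]2[C@H](OC(=O)C(C)P(=O)(OCC(F)(F)F)OCC(F)(F)F)[C@@H]3[C@@](C)([C@H](O[Si](C)(C)C(C)(C)C)[C@H]2O1)[C@H]2CC[C@]3(C)O2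
A1 | alternative 1 | (1E,3E)-buta-1,3-diene-1,4-diyl diacetate | CC(=O)O/C=C/C=C/OC(C)=O
A2 | alternative 1 | ethyl (E)-3-methyl-4-oxobut-2-enoate | CCOC(=O)/C=C(\C)C=O
A3 | alternative 1 | ethyl 2,5-diacetoxy-6-formyl-6-methylcyclohex-3-ene-1-carboxylate, four centres as in 33 | CCOC(=O)[C@@H]1[C@@H](OC(C)=O)C=C[C@@H](OC(C)=O)[C@@]1(C)C=O
A4 | alternative 2 | 7-oxabicyclo[2.2.1]heptane with exo-fused γ-lactone (C6 and future C14) and endo methyl ester (C9) on C10 | O=C1OC[C@@H]2[C@@]1(C(=O)OC)[C@H]1CC[C@]2(C)O1
A5 | alternative 3 | 9-O-triethylsilyl ether of 33 | C=C1C(=O)O[C@H]2[C@@H]1[C@H](OC(=O)/C(C)=C\C)[C@@H]1[C@@](C)([C@@H]2O[Si](CC)(CC)CC)[C@H]2CC[C@]1(C)O2
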